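Readings and results stem from a simulated flask for an exercise, and the scatter is random.

The target in the flask I reckoned as a share of what survives the protic impurity, not as a yield on the charge.

| setting | south-east | south-west | flask |
|---|---|---|---|
| starting material | 20 mM | 20 mM | 20 mM |
| protic impurity | 5 mM | 20 mM | 10.0 mM |
| remark | run made earlier | run made earlier |  |
| time |  |  | 4.0 d |

| run | time / d | starting material / % | target / % |
|---|---|---|---|
| south-east | 1.04 | 19 | 35 |
| south-east | 2.08 | 17 | 37 |
| south-east | 3.00 | 17 | 38 |
| south-east | 4.00 | 16 | 34 |
| south-west | 0.333 | 3 | 8 |
| south-west | 0.833 | 2 | 5 |
| south-west | 1.67 | 1 | 3 |
| south-west | 4.00 | 1 | 0 |

(readings scatter by 1.5 percentage points)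

- why nothing more happens at 4.0 d, or that something still does (all of the starting material has reacted / it is still moving / forward and back rates have come level)
- how much of the starting material has reacted by 4.0 d
- how much target there is at 4.0 d, in percent of the starting material charged
- how much isomer of the product B there is at 4.0 d, in percent of the starting material charged
- amount of target if the flask were left three thousand times as long, in percent of the starting material charged

- the analysis behind the earlier runs scatters by 1.5 percentage points, standard deviation
- the reaction counts as stopped when no species that holds the starting material changes by six tenths of a point or more over the second half of the time

I supposed that one impurity removes one starting material for good, which makes the impurity, charged in the flask at less than the starting material, the limiting reagent of that loss. The surviving fraction f is then one minus the impurity charge over the starting-material charge. In the south-east run f was 75.0 % and the target read on average 36.0 %, so s, the target over f, came to 48.0 %, the target's share of the survivors. The starting material averaged 17.2 % there.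

My first way gave the flask f = 50.0 %, hence 24.0 % target and a pool of target plus starting material of 35.5 %. My second way interpolated the logarithm of that pool linearly in impurity, between the south-east reading of 50.0 % at 4.00 d and the south-west reading of 1.00 % at 4.00 d; it gave 13.6 %. The two parted widely.

The second way assumes a drain that lasts. But a steady first-order drain of the south-east pool from the whole charge, passing 54.0 % at 1.04 d, would have left 9.35 % at 4.00 d, and 50.0 % was read. I kept the first way. For the flask I committed to forward and back rates come level, 88.5 % reacted, 24.0 % target then and much later, and, counting the unread remainder of the survivors as isomer of the product B, 14.5 % of it.

The forecast said that it is still moving, with 97 % reacted, 7 % target, 90 % isomer of the product B and finally 0 % target, on the ground that “that titration-like capacity gives about 90% B”.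

In the flask forward and back rates have come level, with 88.6 % reacted, 24.0 % target, 9.57 % isomer of the product B, and 24.0 % target in the very long run. Beside them the flask held 5.04 % isomer of the product A at 4.00 d.

    starting material ⇌ target (K = 2.10, k = 0.110 /h)
    target ⇌ isomer of the product A (K = 0.210, k = 0.100 /h)
    isomer of the product A ⇌ isomer of the product B (K = 1.90, k = 0.0360 /h)
    isomer of the product B ⇌ starting material (k = 0.0560 /h)
    starting material + protic impurity → quenched substrate (k = 85.0 /M/h)

For the neighbouring flask, with 50 mM of starting material and the same 10.0 mM of impurity, f is 80.0 %, so s gives 38.4 % target. That neighbouring flask gave 38.4 % target, with 81.7 % reacted and 20.0 % as quenched substrate.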